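The earlier runs and the new flask are calculated with constants of no real substance, and the scatter is random.

In a one-step world each substrate runs down by its own law, and the ratio [left-handed product]/[right-handed product] simply follows from that. With interconversion of the substrates among the steps under discussion, the excess turns on a crossing. Where the two substrates interconvert quickly against their consumption, they stay equal and the ratio holds from the first minute; where they interconvert slowly, the left-handed substrate thins out and the ratio falls.

| flask | left-handed substrate | right-handed substrate | reagent | free catalyst | added ligand | remark | time |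
|---|---|---|---|---|---|---|---|
| Thursday's | 0.41 M | 0.41 M | 1.23 M | 41 mM | 130 mM | run made earlier |  |
| Monday's | 0.41 M | 0.41 M | 1.23 M | 41 mM | 280 mM | run made earlier |  |
| flask | 0.41 M | 0.41 M | 1.23 M | 41 mM | 190 mM |  | 1.5 h |

| run | time / min | left-handed product / % | right-handed product / % |
|---|---|---|---|
| Thursday's | 10.0 | 5.3 | 0.9 |
| Thursday's | 20.0 | 9.9 | 1.7 |
| Thursday's | 30.0 | 13.4 | 2.0 |
| Thursday's | 40.0 | 16.9 | 2.5 |
| Thursday's | 50.0 | 19.8 | 3.3 |
| Thursday's | 60.0 | 23.1 | 3.4 |
| Thursday's | 80.0 | 26.7 | 4.9 |
| Monday's | 10.0 | 3.7 | 0.1 |
| Monday's | 20.0 | 8.2 | 0.7 |
| Monday's | 30.0 | 10.4 | 1.1 |
| Monday's | 40.0 | 13.6 | 1.9 |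
| Monday's | 50.0 | 16.3 | 2.8 |
| Monday's | 60.0 | 17.2 | 2.2 |
| Monday's | 80.0 | 20.9 | 2.9 |

(each reading ± 0.3 percentage points)

- free catalyst is single-handed; left-handed substrate and right-handed substrate are mirror images of each other, charged as a racemate, each of them at the stated concentration
- steps under discussion: 2 reagent -> self-condensation product; reagent + free catalyst + left-handed substrate -> free catalyst + left-handed product; free catalyst -> spent catalyst; free catalyst + added ligand <-> idle complex; reagent + free catalyst + right-handed substrate -> free catalyst + right-handed product; left-handed substrate <-> right-handed substrate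
- an excess is the difference of the two amounts in percent of their sum
- an excess is below zero if the other one leads

- excess of left-handed product over right-handed product in the product at 2.0 min
- excess of left-handed product over right-handed product in the product at 1.5 h
- part of the left-handed substrate and right-handed substrate charged together that has reacted at 1.5 h

Pooling both runs at 60.0 min and 80.0 min, I read 6.56 as the selectivity factor, the rate of left-handed over right-handed product at equal substrate. The excess is then this ratio minus one over the ratio plus one, 73.5%. My objection is that without interconversion, Thursday's left-handed substrate at 80.0 min is down to 0.517 of the right-handed, so the ratio should sink late. The pooled ratio of product made reads 6.93 up to 40.0 min and 5.03 from there to 80.0 min, lower than before. But that later figure rests on 3.40% of right-handed product, uncertain by 0.6 percentage points, so these readings do not separate the two cases. I commit, as a wager, to a constant ratio: 73.5% at both asked times.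

The forecast, finding “no clear sign of racemisation”, gives 78% at 2.0 min, 71% at 1.5 h and 30% reacted. My excess lies below the forecast's at 2.0 min and above it at 1.5 h.

The flask gives 72.9% at 2.0 min, 72.9% at 1.5 h and 29.8% reacted, so the forecast's early excess stands 5.1 points high.

    2 reagent → self-condensation product (k = 6.40 × 10⁻⁵ M⁻¹ s⁻¹)
    reagent + free catalyst + left-handed substrate → free catalyst + left-handed product (k = 0.00570 M⁻² s⁻¹)
    free catalyst → spent catalyst (k = 2.10 × 10⁻⁷ s⁻¹)
    free catalyst + added ligand ⇌ idle complex, settled at all times (K = 3.60 M⁻¹)
    reagent + free catalyst + right-handed substrate → free catalyst + right-handed product (k = 8.90 × 10⁻⁴ M⁻² s⁻¹)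
    left-handed substrate ⇌ right-handed substrate (k = 0.0150 s⁻¹)

The relaxation half-life of the two substrates by their interconversion alone, both ways together, is 0.385 min, short against 1.5 h. Applied to the part reacted in this flask at 1.5 h, my ratio puts 25.9% of the charge into left-handed product. In the neighbour flask charged with 0.16 M of free catalyst, the ratio again gives 73.5%. That flask computes to 72.7% with 69.4% reacted and 59.9% left-handed product, more than the half of the charge that was left-handed.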